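One sum holds steady in these flasks once J has become D, leaving aside Z → L: z − y − κ ln y, where y is D and z is Z plus E, both as fractions of the J charged.

| setting | dusk | summer | spring |
|---|---|---|---|
| J | 0.14 M | 0.14 M | 0.14 M |
| Z | 0.252 M | 0.252 M | 0.252 M |
| temperature | 105 °C | 120 °C | 90 °C |
| time | 8.0 min | 8.0 min | 8.0 min |

    J → D (k1 = 0.0439 s⁻¹, Ea1 = 93.0 kJ mol⁻¹)
    D + E → D.E (k2 = 0.0150 L mol⁻¹ s⁻¹, Ea2 = 53.0 kJ mol⁻¹)
    E → G (k3 = 7.56 × 10⁻⁴ s⁻¹, Ea3 = 111 kJ mol⁻¹)
    Z → E (k4 = 0.00550 s⁻¹, Ea4 = 102 kJ mol⁻¹)
    Z → L (k5 = 1.17 × 10⁻⁵ s⁻¹, Ea5 = 114 kJ mol⁻¹)
    D.E → Q (k6 = 0.00356 s⁻¹, Ea6 = 93.0 kJ mol⁻¹)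
    (constants at 90 °C)

1. which of these there is most of at the end, counted by the J in it, dusk (J / D.E / Q / D)
2. which of these there is most of at the end, counted by the J in it, summer (J / D.E / Q / D)
3. which of these there is most of at the end, counted by the J in it, spring (J / D.E / Q / D)
4. the largest of these amounts at the end, in percent of the J charged, dusk
5. the largest of these amounts at the end, in percent of the J charged, summer
6. the largest of these amounts at the end, in percent of the J charged, spring

**Your hunch.** You expected more heat to carry more J on to Q. I doubted it, because heat favours E → G over capture by D. The sum shows what that costs. Capture spends one E per D, while E → G burns E in step with ln y. The weight κ is the constant of E → G over that of D + E → D.E times the J charged, the inverse of a selectivity factor, and in summer it is 1.56, against 0.360 in spring, so summer wastes more E per capture.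

**Summer reckoned.** In summer J has a half-life of 0.0251 min and Z one of 0.160 min, so D is in place first, and Z → L takes hardly any Z. E then has a half-life of 0.924 min against E → G, far shorter than the run, so I took z to fall from 1.80 to nothing. That gives 1.80 = 1 − y − κ ln y. Iterating from y = 0.5, I got 43.4% first and settled at 44.9%. D.E drains with a half-life of 0.309 min, shorter than the run, so I committed to Q at 55.1%.

**Cooler flasks.** The E → G half-life is 3.56 min in dusk and 15.3 min in spring, the latter longer than the run. E therefore remains at the end of spring, the sum needs the clock there, and my reckoning stopped at saying that D stands above the root.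

The forecast gave Q at 64.5% for dusk, Q at 54.5% for summer and D at 46% for spring, saying of summer that “E→G competes harder”.

**The result.** The flasks ended with Q at 65.2% in dusk, Q at 54.8% in summer and D at 46.0% in spring. In summer, where κ is 1.56 and the E → G half-life is shorter than the run, D read 45.2% against my 44.9%, with E down to 1.15 × 10⁻⁴ M. In dusk, E still stood at 0.0270 M after 8.00 min, but with κ at 0.771 the root is 25.5%, and D read 25.7% after 80.0 min.

(The constants used here are assumed; the result is computed.)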